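**Plan**

- Retrosynthesis: the enyne is cut at C1≡C2 (Colvin homologation) and C3=C4 (cross-metathesis) back to an allyl arm; C12–Br and C10–OAc go back to an anti-1,3-diol; the C9–O bond of the tetrahydrofuran goes back to a bridged hemiketal; the C9–C10 bond of the oxocane is cut to two ester carbons.
- The acyclic ether diester is cut at C5–C6 (allylboration), C7–C8 (glycolate alkylation), O–C7 (carbenoid O–H insertion) and C11–C12 (aldol).
- Forward: the C7–O–C13 chain is grown from methyl (R)-2-hydroxybutanoate (steps 1–11); the oxocane closes first (step 12), the tetrahydrofuran second (steps 13–14); C10, C12 and the enyne are finished last (steps 15–20).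
- Enabling feature (C1 = alkyne CH to C15 = ethyl CH3): C9 and C10 are neighbouring oxygen-bearing carbons inside the eight-membered C7–O–C13 ether ring, so both can be the acyl carbons of a diester whose two arms already hang on the ether oxygen.
- Stereochemistry: C13 from the chiral pool; C12 by chelation-controlled aldol; C7 by an oxazolidinone auxiliary; C6 by Ipc2B-allyl (matched with the Felkin preference); C9 by the bicyclic frame; C10 by hydroxyl-directed reduction from C12–OH; C12–Br by SN2 inversion; the E alkene by metathesis.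

Key step: step 12

Remark: chain numbering C1–C15 is used in the text, and locants 1, 3, 4, 6, 7, 9, 10 of the bicyclic names are C7, C13, C12, C10, C9, C6, C8; compounds 23–25 are carried as C10 epimer mixtures because steps 15–17 reset this centre (TBS = tert-butyldimethylsilyl, TES = triethylsilyl, Ipc = isopinocampheyl).

Step 1
Reactants: 1 methyl (R)-2-hydroxybutanoate; 2 tert-butyl diazoacetate
Product: 3 tert-butyl 2-{[(2R)-1-methoxy-1-oxobutan-2-yl]oxy}acetate
Conditions: Rh2(OAc)4 (1 mol %), CH2Cl2, 23 °C, slow addition of 2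
Reagents that add atoms: none
Why: Rhodium-carbenoid O–H insertion attaches the future C7 carbon to the C13 oxygen under neutral conditions, so the chiral-pool centre C13 (R) of the α-hydroxy ester is not epimerised.

Step 2
Reactants: 3 tert-butyl 2-{[(2R)-1-methoxy-1-oxobutan-2-yl]oxy}acetate
Product: 4 tert-butyl 2-{[(2R)-1-oxobutan-2-yl]oxy}acetate
Conditions: iBu2AlH (1.05 equiv), CH2Cl2, −78 °C; MeOH, aq. KNaC4H4O6
Reagents that add atoms: none
Why: Partial iBu2AlH reduction of the methyl ester should stop at the aldehyde through the stable tetrahedral aluminate at −78 °C, the bulkier tert-butyl ester reacting much more slowly.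

Step 3
Reactants: 4 tert-butyl 2-{[(2R)-1-oxobutan-2-yl]oxy}acetate; 5 1-(tert-butyldimethylsilyloxy)-1-methoxyethene
Product: 6 methyl (3R,4R)-4-(2-tert-butoxy-2-oxoethoxy)-3-hydroxyhexanoate
Conditions: MgBr2·OEt2 (3 equiv), CH2Cl2, −78 → 0 °C; 1 M HCl work-up
Reagents that add atoms: none
Why: Chelation-controlled Mukaiyama aldol addition, in which Mg bridges the aldehyde and ether oxygens and the ketene acetal attacks the face of the five-membered chelate opposite the ethyl group, should set C12 as R (syn to C13–O).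

Step 4
Reactants: 6 methyl (3R,4R)-4-(2-tert-butoxy-2-oxoethoxy)-3-hydroxyhexanoate
Product: 8 2-{[(3R,4R)-4-(tert-butyldimethylsilyloxy)-6-methoxy-6-oxohexan-3-yl]oxy}acetic acid, via silyl ester 7 (not isolated)
Conditions: TBSOTf (3 equiv), 2,6-lutidine (5 equiv), CH2Cl2, 0 → 23 °C; then K2CO3, MeOH/THF/H2O, 0 °C, acidify to pH 4
Reagents that add atoms: tert-butyldimethylsilyl triflate, CC(C)(C)[Si](C)(C)OS(=O)(=O)C(F)(F)F
Why: The silyl triflate silylates the C12 hydroxyl and also converts the tert-butyl ester into the silyl ester with loss of isobutene (silyl-triflate ester cleavage), and the silyl ester is hydrolysed selectively on mild aqueous work-up.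

Step 5
Reactants: 8 2-{[(3R,4R)-4-(tert-butyldimethylsilyloxy)-6-methoxy-6-oxohexan-3-yl]oxy}acetic acid; 9 (S)-4-benzyl-2-oxazolidinone
Product: 11 methyl (3R,4R)-4-{2-[(4S)-4-benzyl-2-oxo-1,3-oxazolidin-3-yl]-2-oxoethoxy}-3-(tert-butyldimethylsilyloxy)hexanoate, via mixed anhydride 10 (not isolated)
Conditions: t-BuCOCl, Et3N, THF, −78 → 0 °C; then 9 pre-treated with n-BuLi (THF, −78 °C), −78 → 0 °C
Reagents that add atoms: none
Why: Mixed pivalic anhydride activation followed by N-acylation of the lithiated oxazolidinone is the standard entry to N-glycolyl imides, attack taking place at the unhindered glycolyl carbonyl.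

Step 6
Reactants: 11 methyl (3R,4R)-4-{2-[(4S)-4-benzyl-2-oxo-1,3-oxazolidin-3-yl]-2-oxoethoxy}-3-(tert-butyldimethylsilyloxy)hexanoate; 12 tert-butyl bromoacetate
Product: 13 tert-butyl (3R)-4-[(4S)-4-benzyl-2-oxo-1,3-oxazolidin-3-yl]-3-{[(3R,4R)-4-(tert-butyldimethylsilyloxy)-6-methoxy-6-oxohexan-3-yl]oxy}-4-oxobutanoate
Conditions: NaN(SiMe3)2 (1.1 equiv), THF, −78 °C; 12 (3 equiv), −78 → −45 °C
Reagents that add atoms: none
Why: Evans alkylation of the chelated Z sodium enolate of the N-glycolyl imide with a reactive α-bromo ester, in which the benzyl group blocks one enolate face, should form the C7–C8 bond with C7 as R.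

Step 7
Reactants: 13 tert-butyl (3R)-4-[(4S)-4-benzyl-2-oxo-1,3-oxazolidin-3-yl]-3-{[(3R,4R)-4-(tert-butyldimethylsilyloxy)-6-methoxy-6-oxohexan-3-yl]oxy}-4-oxobutanoate
Product: 14 tert-butyl (3R)-3-{[(3R,4R)-4-(tert-butyldimethylsilyloxy)-6-methoxy-6-oxohexan-3-yl]oxy}-4-hydroxybutanoate
Conditions: NaBH4, THF/H2O (4:1), 0 °C
Reagents that add atoms: none
Why: Reductive removal of the auxiliary, in which NaBH4 in wet THF reduces the activated exocyclic imide carbonyl to the primary alcohol (C6) and leaves the methyl and tert-butyl esters, the γ-hydroxy tert-butyl ester being slow to lactonise.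

Step 8
Reactants: 14 tert-butyl (3R)-3-{[(3R,4R)-4-(tert-butyldimethylsilyloxy)-6-methoxy-6-oxohexan-3-yl]oxy}-4-hydroxybutanoate
Product: 15 tert-butyl (3R)-3-{[(3R,4R)-4-(tert-butyldimethylsilyloxy)-6-methoxy-6-oxohexan-3-yl]oxy}-4-oxobutanoate
Conditions: Dess–Martin periodinane, NaHCO3, CH2Cl2, 0 → 23 °C; used crude
Reagents that add atoms: none
Why: Dess–Martin oxidation gives the α-alkoxy aldehyde under buffered, non-basic conditions that should not epimerise C7.

Step 9
Reactants: 15 tert-butyl (3R)-3-{[(3R,4R)-4-(tert-butyldimethylsilyloxy)-6-methoxy-6-oxohexan-3-yl]oxy}-4-oxobutanoate; 16 allylmagnesium bromide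
Product: 18 tert-butyl (3R,4S)-3-{[(3R,4R)-4-(tert-butyldimethylsilyloxy)-6-methoxy-6-oxohexan-3-yl]oxy}-4-hydroxyhept-6-enoate, via borinate 17 (not isolated)
Conditions: (−)-Ipc2BOMe (from (+)-α-pinene), 16, Et2O, 0 → 23 °C; then 15, −78 °C; NaBO3·4H2O, THF/H2O, 23 °C
Reagents that add atoms: none
Why: Brown allylboration through a closed chair transition state, in which the reagent made from (−)-Ipc2BOMe adds to the si face of the aldehyde, the face also preferred by the Felkin–Anh/Cornforth model for this α-alkoxy aldehyde (matched pair), should give the 6S alcohol anti to C7–O.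

Step 10
Reactants: 18 tert-butyl (3R,4S)-3-{[(3R,4R)-4-(tert-butyldimethylsilyloxy)-6-methoxy-6-oxohexan-3-yl]oxy}-4-hydroxyhept-6-enoate
Product: 20 (3R,4S)-3-{[(3R,4R)-4-(tert-butyldimethylsilyloxy)-6-methoxy-6-oxohexan-3-yl]oxy}-4-(triethylsilyloxy)hept-6-enoic acid, via silyl ester 19 (not isolated)
Conditions: TESOTf (3 equiv), 2,6-lutidine (5 equiv), CH2Cl2, 0 → 23 °C; then pH 7 buffer, THF
Reagents that add atoms: triethylsilyl triflate, CC[Si](CC)(CC)OS(=O)(=O)C(F)(F)F
Why: Excess silyl triflate silylates the C6 hydroxyl and cleaves the tert-butyl ester to the triethylsilyl ester, which hydrolyses on buffered work-up, so the C6 oxygen is capped before a lactonisable C9 ester is present.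

Step 11
Reactants: 20 (3R,4S)-3-{[(3R,4R)-4-(tert-butyldimethylsilyloxy)-6-methoxy-6-oxohexan-3-yl]oxy}-4-(triethylsilyloxy)hept-6-enoic acid
Product: 21 methyl (3R,4S)-3-{[(3R,4R)-4-(tert-butyldimethylsilyloxy)-6-methoxy-6-oxohexan-3-yl]oxy}-4-(triethylsilyloxy)hept-6-enoate
Conditions: Me3SiCHN2, MeOH/toluene (1:4), 0 °C
Reagents that add atoms: (trimethylsilyl)diazomethane, C[Si](C)(C)C=[N+]=[N-]
Why: Esterification with (trimethylsilyl)diazomethane in methanol methylates the acid under neutral conditions that leave both silyl ethers untouched.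

Step 12
Reactants: 21 methyl (3R,4S)-3-{[(3R,4R)-4-(tert-butyldimethylsilyloxy)-6-methoxy-6-oxohexan-3-yl]oxy}-4-(triethylsilyloxy)hept-6-enoate
Product: 22 (2R,3R,5Z,8R)-3-(tert-butyldimethylsilyloxy)-2-ethyl-8-[(1S)-1-(triethylsilyloxy)but-3-en-1-yl]-5,6-bis(trimethylsilyloxy)-3,4,7,8-tetrahydro-2H-oxocine
Conditions: Na dispersion (5 equiv), Me3SiCl (6 equiv), toluene, 110 °C, slow addition of 21
Reagents that add atoms: chlorotrimethylsilane, C[Si](C)(C)Cl
Why: Sodium transfers an electron to each ester carbonyl, the two ketyl radical anions couple on the metal surface to make C9–C10, both methoxides are lost, and the 1,2-diketone is reduced further to the enediolate, which Me3SiCl silylates on both oxygens (acyloin condensation in its Rühlmann form). The closest known reaction type is the acyloin cyclisation of α,ω-diesters to medium rings, for which eight-membered rings are a standard case. The oxocane closes by joining the two terminal acyl carbons of a chain that already contains the C7–O–C13 ether, that is by a carbon–carbon bond between two like-polarised centres held on the sodium surface and not by an end-to-end nucleophilic attack. No stereocentre is formed, C6, C7, C12 and C13 are not α to a carbonyl, and the enediol double bond can only be cis in the eight-membered ring. The step needs chemoselectivity for the two methyl esters over the silyl ethers and the terminal alkene, which are inert to Na in toluene, and it needs suppression of β-elimination at C7–O and C12–OSi and of Dieckmann closure. Me3SiCl secures this by removing methoxide as Me3SiOMe and by capping the enediolate, so that neither base nor a free β-oxygenated ketone is present.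

Step 13
Reactants: 22 (2R,3R,5Z,8R)-3-(tert-butyldimethylsilyloxy)-2-ethyl-8-[(1S)-1-(triethylsilyloxy)but-3-en-1-yl]-5,6-bis(trimethylsilyloxy)-3,4,7,8-tetrahydro-2H-oxocine
Product: 24 (1R,3R,4R,6RS,7R,9S)-4-(tert-butyldimethylsilyloxy)-3-ethyl-9-(prop-2-en-1-yl)-2,8-dioxabicyclo[5.2.1]decane-6,7-diol, via hydroxy ketol 23 (not isolated)
Conditions: AcOH/THF/H2O (3:1:1), 23 → 45 °C
Reagents that add atoms: none
Why: Mild aqueous acid cleaves the two enol silyl ethers and the triethylsilyl ether but not the TBS ether, the two ketols interconvert through the enediol, and the 9-oxo isomer is drained as the five-membered bridged hemiketal with the C6 hydroxyl (hemiketalisation under thermodynamic control), whereas a six-membered hemiketal at C10 would need a boat tetrahydropyran spanned 1,4 by four atoms.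

Step 14
Reactants: 24 (1R,3R,4R,6RS,7R,9S)-4-(tert-butyldimethylsilyloxy)-3-ethyl-9-(prop-2-en-1-yl)-2,8-dioxabicyclo[5.2.1]decane-6,7-diol
Product: 25 (1R,3R,4R,6RS,7R,9S)-4-(tert-butyldimethylsilyloxy)-3-ethyl-9-(prop-2-en-1-yl)-2,8-dioxabicyclo[5.2.1]decan-6-ol
Conditions: Et3SiH (5 equiv), BF3·OEt2 (3 equiv), CH2Cl2, −78 → −30 °C
Reagents that add atoms: none
Why: Ionic hydrogenation of the hemiketal, in which BF3 ionises the C9 hydroxyl to the bridged oxocarbenium ion and Et3SiH delivers hydride to its only open (exo) face, fixes C9 as R by the bicyclic frame, and a competing 1,2-hydride shift from C10 would only give ketone 26 one step early.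

Step 15
Reactants: 25 (1R,3R,4R,6RS,7R,9S)-4-(tert-butyldimethylsilyloxy)-3-ethyl-9-(prop-2-en-1-yl)-2,8-dioxabicyclo[5.2.1]decan-6-ol
Product: 26 (1R,3R,4R,7R,9S)-4-(tert-butyldimethylsilyloxy)-3-ethyl-9-(prop-2-en-1-yl)-2,8-dioxabicyclo[5.2.1]decan-6-one
Conditions: Dess–Martin periodinane, NaHCO3, CH2Cl2, 23 °C
Reagents that add atoms: none
Why: Dess–Martin oxidation merges both C10 epimers into one α-alkoxy ketone without base that could eliminate the β-silyloxy group.

Step 16
Reactants: 26 (1R,3R,4R,7R,9S)-4-(tert-butyldimethylsilyloxy)-3-ethyl-9-(prop-2-en-1-yl)-2,8-dioxabicyclo[5.2.1]decan-6-one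
Product: 27 (1R,3R,4R,7R,9S)-3-ethyl-4-hydroxy-9-(prop-2-en-1-yl)-2,8-dioxabicyclo[5.2.1]decan-6-one
Conditions: HF·pyridine, pyridine, THF, 0 → 23 °C
Reagents that add atoms: none
Why: Fluoride-mediated desilylation under mildly acidic conditions frees the C12 hydroxyl without the base-induced β-elimination that a β-hydroxy ketone would suffer.

Step 17
Reactants: 27 (1R,3R,4R,7R,9S)-3-ethyl-4-hydroxy-9-(prop-2-en-1-yl)-2,8-dioxabicyclo[5.2.1]decan-6-one
Product: 28 (1R,3R,4R,6R,7R,9S)-3-ethyl-9-(prop-2-en-1-yl)-2,8-dioxabicyclo[5.2.1]decane-4,6-diol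
Conditions: Me4NBH(OAc)3 (5 equiv), MeCN/AcOH (1:1), −30 °C
Reagents that add atoms: none
Why: Evans–Saksena hydroxyl-directed reduction, in which the C12 oxygen binds the triacetoxyborohydride and hydride is delivered intramolecularly to the face of the C10 carbonyl on which C12–O stands, should give the 1,3-anti diol with C10 as R.

Step 18
Reactants: 28 (1R,3R,4R,6R,7R,9S)-3-ethyl-9-(prop-2-en-1-yl)-2,8-dioxabicyclo[5.2.1]decane-4,6-diol
Product: 30 (1R,3R,4S,6R,7R,9S)-4-bromo-3-ethyl-9-(prop-2-en-1-yl)-2,8-dioxabicyclo[5.2.1]decan-6-yl acetate, via cyclic orthoester 29 (not isolated)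
Conditions: MeC(OMe)3, PPTS (cat.), CH2Cl2, 23 °C; concentrate; AcBr, CH2Cl2, 0 → 23 °C
Reagents that add atoms: trimethyl orthoacetate, CC(OC)(OC)OC; acetyl bromide, CC(=O)Br
Why: Orthoester-based acetoxy bromide formation from a 1,3-diol, in which acetyl bromide ionises the cyclic orthoacetate to a 1,3-dioxan-2-ylium ion that bromide opens by SN2, should invert C12 to S and leave the acetate on C10 with retention, because the rear of C12 (next to H13) is open while the rear of C10 lies on the side of the C6–O bridge.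

Step 19
Reactants: 30 (1R,3R,4S,6R,7R,9S)-4-bromo-3-ethyl-9-(prop-2-en-1-yl)-2,8-dioxabicyclo[5.2.1]decan-6-yl acetate; 31 (E)-crotonaldehyde
Product: 32 (1R,3R,4S,6R,7R,9S)-4-bromo-3-ethyl-9-[(2E)-4-oxobut-2-en-1-yl]-2,8-dioxabicyclo[5.2.1]decan-6-yl acetate
Conditions: 31 (10 equiv), second-generation Grubbs catalyst RuCl2(=CHPh)(H2IMes)(PCy3) (5 mol %), CH2Cl2, 40 °C
Reagents that add atoms: none
Why: Olefin cross-metathesis of the terminal alkene with excess crotonaldehyde should give the conjugated E enal under thermodynamic control, the secondary bromide and the acetate being inert to the ruthenium carbene.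

Step 20
Reactants: 32 (1R,3R,4S,6R,7R,9S)-4-bromo-3-ethyl-9-[(2E)-4-oxobut-2-en-1-yl]-2,8-dioxabicyclo[5.2.1]decan-6-yl acetate
Product: 33 (1R,3R,4S,6R,7R,9S)-4-bromo-3-ethyl-9-[(2E)-pent-2-en-4-yn-1-yl]-2,8-dioxabicyclo[5.2.1]decan-6-yl acetate
Conditions: Me3SiCHN2 (1.3 equiv), LiN(iPr)2 (1.25 equiv), THF, −78 °C; then 32, −78 → 0 °C
Reagents that add atoms: (trimethylsilyl)diazomethane, C[Si](C)(C)C=[N+]=[N-]
Why: Colvin rearrangement, in which lithiated (trimethylsilyl)diazomethane adds to the aldehyde, silanolate and N2 are lost and the alkylidene carbene undergoes a 1,2-hydrogen shift, should give the terminal alkyne with the E alkene intact, the aldehyde reacting far faster than the acetate at −78 °C.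

**Compound list**

1 | methyl (R)-2-hydroxybutanoate | CC[C@@H](O)C(=O)OC | starting material
2 | tert-butyl diazoacetate | CC(C)(C)OC(=O)C=[N+]=[N-] | starting material
3 | tert-butyl 2-{[(2R)-1-methoxy-1-oxobutan-2-yl]oxy}acetate | CC[C@@H](OCC(=O)OC(C)(C)C)C(=O)OC | intermediate
4 | tert-butyl 2-{[(2R)-1-oxobutan-2-yl]oxy}acetate | CC[C@@H](OCC(=O)OC(C)(C)C)C=O | intermediate
5 | 1-(tert-butyldimethylsilyloxy)-1-methoxyethene | C=C(OC)O[Si](C)(C)C(C)(C)C | starting material
6 | methyl (3R,4R)-4-(2-tert-butoxy-2-oxoethoxy)-3-hydroxyhexanoate | CC(C)(C)OC(=O)CO[C@H](CC)[C@H](O)CC(=O)OC | intermediate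
7 | tert-butyldimethylsilyl 2-{[(3R,4R)-4-(tert-butyldimethylsilyloxy)-6-methoxy-6-oxohexan-3-yl]oxy}acetate | CC(C)(C)[Si](C)(C)OC(=O)CO[C@H](CC)[C@H](O[Si](C)(C)C(C)(C)C)CC(=O)OC | intermediate
8 | 2-{[(3R,4R)-4-(tert-butyldimethylsilyloxy)-6-methoxy-6-oxohexan-3-yl]oxy}acetic acid | OC(=O)CO[C@H](CC)[C@H](O[Si](C)(C)C(C)(C)C)CC(=O)OC | intermediate
9 | (S)-4-benzyl-2-oxazolidinone | O=C1N[C@@H](Cc2ccccc2)CO1 | starting material
10 | mixed anhydride of acid 8 with pivalic acid | CC(C)(C)C(=O)OC(=O)CO[C@H](CC)[C@H](O[Si](C)(C)C(C)(C)C)CC(=O)OC | intermediate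
11 | methyl (3R,4R)-4-{2-[(4S)-4-benzyl-2-oxo-1,3-oxazolidin-3-yl]-2-oxoethoxy}-3-(tert-butyldimethylsilyloxy)hexanoate | O=C1OC[C@H](Cc2ccccc2)N1C(=O)CO[C@H](CC)[C@H](O[Si](C)(C)C(C)(C)C)CC(=O)OC | intermediate
12 | tert-butyl bromoacetate | CC(C)(C)OC(=O)CBr | starting material
13 | tert-butyl (3R)-4-[(4S)-4-benzyl-2-oxo-1,3-oxazolidin-3-yl]-3-{[(3R,4R)-4-(tert-butyldimethylsilyloxy)-6-methoxy-6-oxohexan-3-yl]oxy}-4-oxobutanoate | O=C1OC[C@H](Cc2ccccc2)N1C(=O)[C@@H](CC(=O)OC(C)(C)C)O[C@H](CC)[C@H](O[Si](C)(C)C(C)(C)C)CC(=O)OC | intermediate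
14 | tert-butyl (3R)-3-{[(3R,4R)-4-(tert-butyldimethylsilyloxy)-6-methoxy-6-oxohexan-3-yl]oxy}-4-hydroxybutanoate | OC[C@@H](CC(=O)OC(C)(C)C)O[C@H](CC)[C@H](O[Si](C)(C)C(C)(C)C)CC(=O)OC | intermediate
15 | tert-butyl (3R)-3-{[(3R,4R)-4-(tert-butyldimethylsilyloxy)-6-methoxy-6-oxohexan-3-yl]oxy}-4-oxobutanoate | O=C[C@@H](CC(=O)OC(C)(C)C)O[C@H](CC)[C@H](O[Si](C)(C)C(C)(C)C)CC(=O)OC | intermediate
16 | allylmagnesium bromide | C=CC[Mg]Br | starting material
17 | diisopinocampheylborinate of alcohol 18 (boron on the C6 oxygen) | C=CC[C@H](OB([C@@H]1C[C@@H]2C[C@H]([C@H]1C)C2(C)C)[C@@H]1C[C@@H]2C[C@H]([C@H]1C)C2(C)C)[C@@H](CC(=O)OC(C)(C)C)O[C@H](CC)[C@H](O[Si](C)(C)C(C)(C)C)CC(=O)OC | intermediate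
18 | tert-butyl (3R,4S)-3-{[(3R,4R)-4-(tert-butyldimethylsilyloxy)-6-methoxy-6-oxohexan-3-yl]oxy}-4-hydroxyhept-6-enoate | C=CC[C@H](O)[C@@H](CC(=O)OC(C)(C)C)O[C@H](CC)[C@H](O[Si](C)(C)C(C)(C)C)CC(=O)OC | intermediate
19 | triethylsilyl (3R,4S)-3-{[(3R,4R)-4-(tert-butyldimethylsilyloxy)-6-methoxy-6-oxohexan-3-yl]oxy}-4-(triethylsilyloxy)hept-6-enoate | C=CC[C@H](O[Si](CC)(CC)CC)[C@@H](CC(=O)O[Si](CC)(CC)CC)O[C@H](CC)[C@H](O[Si](C)(C)C(C)(C)C)CC(=O)OC | intermediate
20 | (3R,4S)-3-{[(3R,4R)-4-(tert-butyldimethylsilyloxy)-6-methoxy-6-oxohexan-3-yl]oxy}-4-(triethylsilyloxy)hept-6-enoic acid | C=CC[C@H](O[Si](CC)(CC)CC)[C@@H](CC(=O)O)O[C@H](CC)[C@H](O[Si](C)(C)C(C)(C)C)CC(=O)OC | intermediate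
21 | methyl (3R,4S)-3-{[(3R,4R)-4-(tert-butyldimethylsilyloxy)-6-methoxy-6-oxohexan-3-yl]oxy}-4-(triethylsilyloxy)hept-6-enoate (6S,7R,12R,13R diester) | C=CC[C@H](O[Si](CC)(CC)CC)[C@@H](CC(=O)OC)O[C@H](CC)[C@H](O[Si](C)(C)C(C)(C)C)CC(=O)OC | intermediate
22 | (2R,3R,5Z,8R)-3-(tert-butyldimethylsilyloxy)-2-ethyl-8-[(1S)-1-(triethylsilyloxy)but-3-en-1-yl]-5,6-bis(trimethylsilyloxy)-3,4,7,8-tetrahydro-2H-oxocine | C=CC[C@H](O[Si](CC)(CC)CC)[C@H]1C/C(O[Si](C)(C)C)=C(O[Si](C)(C)C)\C[C@@H](O[Si](C)(C)C(C)(C)C)[C@@H](CC)O1 | intermediate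
23 | (2R,3R,5RS,8R)-3-(tert-butyldimethylsilyloxy)-2-ethyl-5-hydroxy-8-[(1S)-1-hydroxybut-3-en-1-yl]oxocan-6-one | C=CC[C@H](O)[C@H]1CC(=O)C(O)C[C@@H](O[Si](C)(C)C(C)(C)C)[C@@H](CC)O1 | intermediate
24 | (1R,3R,4R,6RS,7R,9S)-4-(tert-butyldimethylsilyloxy)-3-ethyl-9-(prop-2-en-1-yl)-2,8-dioxabicyclo[5.2.1]decane-6,7-diol (C9 hemiketal) | C=CC[C@@H]1O[C@]2(O)C[C@H]1O[C@H](CC)[C@H](O[Si](C)(C)C(C)(C)C)CC2O | intermediate
25 | (1R,3R,4R,6RS,7R,9S)-4-(tert-butyldimethylsilyloxy)-3-ethyl-9-(prop-2-en-1-yl)-2,8-dioxabicyclo[5.2.1]decan-6-ol | C=CC[C@@H]1O[C@@H]2C[C@H]1O[C@H](CC)[C@H](O[Si](C)(C)C(C)(C)C)CC2O | intermediate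
26 | (1R,3R,4R,7R,9S)-4-(tert-butyldimethylsilyloxy)-3-ethyl-9-(prop-2-en-1-yl)-2,8-dioxabicyclo[5.2.1]decan-6-one | C=CC[C@@H]1O[C@@H]2C[C@H]1O[C@H](CC)[C@H](O[Si](C)(C)C(C)(C)C)CC2=O | intermediate
27 | (1R,3R,4R,7R,9S)-3-ethyl-4-hydroxy-9-(prop-2-en-1-yl)-2,8-dioxabicyclo[5.2.1]decan-6-one | C=CC[C@@H]1O[C@@H]2C[C@H]1O[C@H](CC)[C@H](O)CC2=O | intermediate
28 | (1R,3R,4R,6R,7R,9S)-3-ethyl-9-(prop-2-en-1-yl)-2,8-dioxabicyclo[5.2.1]decane-4,6-diol | C=CC[C@@H]1O[C@@H]2C[C@H]1O[C@H](CC)[C@H](O)C[C@H]2O | intermediate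
29 | cyclic methyl orthoacetate of diol 28 (2-methoxy-2-methyl-1,3-dioxane across the C10 and C12 oxygens, orthoester carbon as a mixture) | C=CC[C@@H]1O[C@@H]2C[C@H]1O[C@H](CC)[C@H]3C[C@H]2OC(C)(OC)O3 | intermediate
30 | (1R,3R,4S,6R,7R,9S)-4-bromo-3-ethyl-9-(prop-2-en-1-yl)-2,8-dioxabicyclo[5.2.1]decan-6-yl acetate | C=CC[C@@H]1O[C@@H]2C[C@H]1O[C@H](CC)[C@@H](Br)C[C@H]2OC(C)=O | intermediate
31 | (E)-crotonaldehyde | C/C=C/C=O | starting material
32 | (1R,3R,4S,6R,7R,9S)-4-bromo-3-ethyl-9-[(2E)-4-oxobut-2-en-1-yl]-2,8-dioxabicyclo[5.2.1]decan-6-yl acetate | O=C/C=C/C[C@@H]1O[C@@H]2C[C@H]1O[C@H](CC)[C@@H](Br)C[C@H]2OC(C)=O | intermediate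
33 | (1R,3R,4S,6R,7R,9S)-4-bromo-3-ethyl-9-[(2E)-pent-2-en-4-yn-1-yl]-2,8-dioxabicyclo[5.2.1]decan-6-yl acetate (chain numbering 6S,7R,9R,10R,12S,13R) | C#C/C=C/C[C@@H]1O[C@@H]2C[C@H]1O[C@H](CC)[C@@H](Br)C[C@H]2OC(C)=O | target

Total step count: 20
Longest linear sequence: 20 steps (from 1 to 33)

**Steps most likely to fail**

1. Step 12 (acyloin closure). After electron transfer the β-oxygen groups (the C7 ether oxygen, the C12 silyloxy group) may be expelled, or coupling may take place between molecules on the metal surface, so that the oxocane does not close. The fallback makes the same C9–C10 bond by a pinacol coupling. It sets out from diester 21: iBu2AlH (2.2 equiv, CH2Cl2, −78 °C) should give the dialdehyde F1. Low-valent titanium (TiCl3(DME)1.5, Zn–Cu couple, DME, slow addition, 25 °C) should then close the ring as the 9,10-diol F2 (McMurry pinacol cyclisation). Oxidation of its dibutylstannylene acetal (Bu2SnO, then N-bromosuccinimide, CHCl3) should give the ketol triethylsilyl ether F3 together with its 10-oxo regioisomer. The conditions of step 13 then remove the silyl ether and equilibrate both, and the route is rejoined at hemiketal 24.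

2. Step 13 (ketol equilibration and hemiketal formation). The two ketols may interconvert too slowly under acid, so that hydrolysis leaves the 10-oxo isomer or lets it close the six-membered hemiketal. The fallback passes through the symmetrical diketone, where no enolisation is needed. It sets out from 22: Br2 (1.0 equiv, CH2Cl2, −78 °C), which attacks the electron-rich enediol disilyl ether far faster than the terminal alkene, should give the 9,10-diketone F4. AcOH/THF/H2O then removes the triethylsilyl ether, and the C6 hydroxyl adds reversibly to C9 to give the keto hemiketal F5. NaBH4 (MeOH, −78 °C) reduces the remaining C10 carbonyl, and the route is rejoined at 24.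

3. Step 18 (bromo acetate from the diol). Bromide may open the dioxanylium ion at C10 instead of C12, or a ring oxygen may capture the cation, which would give the regioisomeric or rearranged bromide. The fallback differentiates the two hydroxyls stepwise. It sets out from diol 28: AcCl with 2,4,6-collidine (CH2Cl2, −78 °C) should acetylate the less hindered C10 hydroxyl (cis to H9, whereas the C12 hydroxyl is cis to the ethyl group) to give the hydroxy acetate F6. CBr4 and P(n-C8H17)3 (toluene, 70 °C, Appel-type bromination with inversion) then displace the C12 hydroxyl, and the route is rejoined at 30.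

**Further compounds**

F1 | step 12 | (3R,4S)-3-{[(3R,4R)-4-(tert-butyldimethylsilyloxy)-6-oxohexan-3-yl]oxy}-4-(triethylsilyloxy)hept-6-enal | C=CC[C@H](O[Si](CC)(CC)CC)[C@@H](CC=O)O[C@H](CC)[C@H](O[Si](C)(C)C(C)(C)C)CC=O
F2 | step 12 | (2R,3R,8R)-3-(tert-butyldimethylsilyloxy)-2-ethyl-8-[(1S)-1-(triethylsilyloxy)but-3-en-1-yl]oxocane-5,6-diol | C=CC[C@H](O[Si](CC)(CC)CC)[C@H]1CC(O)C(O)C[C@@H](O[Si](C)(C)C(C)(C)C)[C@@H](CC)O1
F3 | step 12 | (2R,3R,8R)-3-(tert-butyldimethylsilyloxy)-2-ethyl-5-hydroxy-8-[(1S)-1-(triethylsilyloxy)but-3-en-1-yl]oxocan-6-one | C=CC[C@H](O[Si](CC)(CC)CC)[C@H]1CC(=O)C(O)C[C@@H](O[Si](C)(C)C(C)(C)C)[C@@H](CC)O1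
F4 | step 13 | (2R,3R,8R)-3-(tert-butyldimethylsilyloxy)-2-ethyl-8-[(1S)-1-(triethylsilyloxy)but-3-en-1-yl]oxocane-5,6-dione | C=CC[C@H](O[Si](CC)(CC)CC)[C@H]1CC(=O)C(=O)C[C@@H](O[Si](C)(C)C(C)(C)C)[C@@H](CC)O1
F5 | step 13 | (1R,3R,4R,7R,9S)-4-(tert-butyldimethylsilyloxy)-3-ethyl-7-hydroxy-9-(prop-2-en-1-yl)-2,8-dioxabicyclo[5.2.1]decan-6-one | C=CC[C@@H]1O[C@]2(O)C[C@H]1O[C@H](CC)[C@H](O[Si](C)(C)C(C)(C)C)CC2=O
F6 | step 18 | (1R,3R,4R,6R,7R,9S)-3-ethyl-4-hydroxy-9-(prop-2-en-1-yl)-2,8-dioxabicyclo[5.2.1]decan-6-yl acetate | C=CC[C@@H]1O[C@@H]2C[C@H]1O[C@H](CC)[C@H](O)C[C@H]2OC(C)=O
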